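All runs are calculated with constants of no real substance; scatter was added.

Start by counting: if one reagent gives one target, the flask can't make more target than its reagent charge over its substrate charge, 90.0 % of the charge, and that fraction is the ceiling. Reagent, charged below the substrate, is then the limiting reagent.

| flask | substrate | reagent | remark | time |
|---|---|---|---|---|
| epsilon | 0.15 M (fed, over 40 h) | 0.090 M | run made earlier |  |
| flask | 0.10 M (fed, over 40 h) | 0.0900 M |  | 10 d |

epsilon run (percent of the substrate charged): time / d: target / % = 0.417: 13; 0.833: 30; 1.25: 37; 1.67: 46; 2.00: 48; 2.50: 48; 3.00: 40

(readings scatter by 2 percentage points)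

- the best time, 10 d at the latest, for target
- the amount of target, in percent of the substrate charged, at that time
- the first time at which target reaches 20 %, in the same percent, in d

- the numbers in the tables scatter with a standard deviation of 2 percentage points
- percentages count the whole charge, also what has not yet gone in

The epsilon run has a ceiling of 60.0 %. Its readings peak at 48 % at 2.00 d, then stand at 40 % at 3.00 d, so as a reading, with its scatter, it reached 0.800 of its ceiling.

My bracket for the flask has two ends. From above I take its ceiling times that share, 72.0 %, since substrate goes into the flask more slowly than into the epsilon run, so I expect target to stand longer under the fall those readings show. From below I take the epsilon peak, 48 %, since the flask's ceiling is higher than the epsilon ceiling.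

The forecast gives 61 % at 2.4 d, inside my bracket, with a range of 53 % to 76 %, whose top lies above mine. Of that range it says: “I therefore skew the estimates upward”. It has the asked level reached at 0.66 d.

The flask gives 65.0 % at 2.23 d, inside the bracket, and reaches the level at 0.546 d, earlier than the forecast.

    substrate + reagent → target (k = 7.50 × 10⁻⁴ L mol⁻¹ s⁻¹)
    substrate + 2 reagent → side product (k = 2.50 × 10⁻⁴ L² mol⁻² s⁻¹)
    target ⇌ isomer of the product (K = 0.720, k = 2.40 × 10⁻⁶ s⁻¹)

At its best time the flask stands at 0.722 of its ceiling, with 8.39 % of its reagent charge still there and 14.8 % of the substrate charged as isomer of the product. Now take the neighbouring flask with 0.054 M of reagent, everything else held. Its ceiling is 54.0 %, and times the epsilon share that makes 43.2 %. That flask gives a best of 42.7 %, and at 10.0 d its target stands at 31.1 %.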